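## Plan

- Retrosynthetic cuts, in order: the C6=C7 bond of the cycloheptenone (aldol condensation), the side-chain bond between the chain CH2 and the tertiary carbinol carbon (fragment union), the C1–C2 bond of the cyclopentane (aldol condensation of an ozonolysis product), and the two ring bonds of a cyclohexene (Diels–Alder). Core atoms are numbered as an azulene: C-1 carries the side chain, C-3a the methyl, C-8a the ring-fusion hydrogen.
- Forward order: Diels–Alder cyclohexene, then ozonolysis/aldol ring contraction to a 1-acetylcyclopentene, hydrogenation, union with the C6 side chain (step 9), oxidation of the side chain, and closure of the seven-membered ring last.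
- Stereochemistry: C-3a/C-8a from a catalyst-controlled Diels–Alder reaction of an (E)-enal (trans arms); C-1 from hydrogenation anti to the cis arm; the carbinol centre from Felkin–Anh addition; the acetoxy centre from a reagent-controlled Shi epoxidation followed by epoxide-to-allylic-alcohol isomerisation.
- Enabling feature: the carbinol carbon is exocyclic on C-1 of the five-membered ring, flanked by ring CH2 (C-2) and by methine C-8a whose CH2 arm is cis. A C-1 acetyl group therefore has one strongly shielded carbonyl face.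
- The 1,4-dioxygenated chain ending in an isopropenyl carbinol is an oxidised homoprenyl group, so the nucleophile can be the plain C6 Grignard reagent. The trans arms on C-3a/C-8a leave the seven-membered aldol closure as the only strain-free one.

Key step: step 9

Abbreviations: TBDPS = tert-butyldiphenylsilyl, TBS = tert-butyldimethylsilyl, TES = triethylsilyl.

Assumption: the carbinol carbon of the 2-silyloxybutyl arm (made in step 4, oxidised in step 15) is carried as both epimers, so compounds 8 to 21 are epimer pairs at that one centre.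

## Route

Step 1
Reactants: 1 3-[(tert-butyldiphenylsilyl)oxy]propanal; 2 2-(triphenylphosphoranylidene)propanal
Product: 3 (2E)-5-[(TBDPS)oxy]-2-methylpent-2-enal
Conditions: PhMe, 90 °C
Reagents that add atoms: none
Why: Wittig olefination with a formyl-stabilised ylide should give the (E)-trisubstituted enal, whose geometry later fixes the trans relation of the two ring arms.

Step 2
Reactants: 3 (2E)-5-[(TBDPS)oxy]-2-methylpent-2-enal; 4 isoprene
Product: 5 (1S,6R)-6-{2-[(TBDPS)oxy]ethyl}-1,4-dimethylcyclohex-3-ene-1-carbaldehyde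
Conditions: isoprene (5 equiv), (R)-o-tolyl-CBS oxazaborolidine [(R)-1-(2-methylphenyl)-3,3-diphenyltetrahydro-1H,3H-pyrrolo[1,2-c][1,3,2]oxazaborole] activated with HNTf2 (20 mol %), CH2Cl2, −40 °C
Reagents that add atoms: none
Why: Enantioselective Diels–Alder reaction of an α-methyl enal under cationic oxazaborolidine catalysis; "para" regiochemistry puts the ring methyl 1,4 to the formyl-bearing carbon, suprafacial addition to the (E)-enal sets formyl and silyloxyethyl trans, and the catalyst (formyl C–H···O organisation, one face of the s-trans enal covered by an aryl group) should direct the diene to the C-2 Si face of 3, with the (R) antipode assigned from the pre-transition-state model and the (S) antipode used if the sense proves opposite.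

Step 3
Reactants: 5 (1S,6R)-6-{2-[(TBDPS)oxy]ethyl}-1,4-dimethylcyclohex-3-ene-1-carbaldehyde
Product: 7 2-[(1R,6R)-6-{2-[(TBDPS)oxy]ethyl}-1,4-dimethylcyclohex-3-en-1-yl]acetaldehyde, via methyl enol ether 6 (not isolated)
Conditions: Ph3P+CH2OMe Cl−, KOtBu, THF, 0 °C → rt; then 2 M HCl, THF, rt
Reagents that add atoms: (methoxymethyl)triphenylphosphonium chloride, COC[P+](c1ccccc1)(c1ccccc1)c1ccccc1.[Cl-]; water, O
Why: Wittig methoxymethylenation of the non-enolisable neopentyl aldehyde and acid hydrolysis of the enol ether is the standard one-carbon homologation, turning the formyl carbon into the future ring CH2 (C-4) without touching the quaternary centre (the change of its descriptor is a priority change only).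

Step 4
Reactants: 7 2-[(1R,6R)-6-{2-[(TBDPS)oxy]ethyl}-1,4-dimethylcyclohex-3-en-1-yl]acetaldehyde
Product: 8 1-[(1R,6R)-6-{2-[(TBDPS)oxy]ethyl}-1,4-dimethylcyclohex-3-en-1-yl]butan-2-ol (both C-2 epimers)
Conditions: EtMgBr, THF, −78 → 0 °C; aq. NH4Cl
Reagents that add atoms: ethylmagnesium bromide, CC[Mg]Br
Why: Grignard addition to an unhindered aldehyde; the new carbinol centre forms without control and both epimers are carried on because it becomes the ring ketone carbon in step 15.

Step 5
Reactants: 8 1-[(1R,6R)-6-{2-[(TBDPS)oxy]ethyl}-1,4-dimethylcyclohex-3-en-1-yl]butan-2-ol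
Product: 9 tert-butyl({1-[(1R,6R)-6-{2-[(TBDPS)oxy]ethyl}-1,4-dimethylcyclohex-3-en-1-yl]butan-2-yl}oxy)dimethylsilane
Conditions: TBSOTf, 2,6-lutidine, CH2Cl2, 0 °C
Reagents that add atoms: tert-butyldimethylsilyl triflate, CC(C)(C)[Si](C)(C)OS(=O)(=O)C(F)(F)F
Why: Silyl ether formation masks the secondary hydroxyl through the oxidative, basic and organometallic steps that follow.

Step 6
Reactants: 9 tert-butyl({1-[(1R,6R)-6-{2-[(TBDPS)oxy]ethyl}-1,4-dimethylcyclohex-3-en-1-yl]butan-2-yl}oxy)dimethylsilane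
Product: 11 (3S,4S)-3-{2-[(TBS)oxy]butyl}-4-{2-[(TBDPS)oxy]ethyl}-3-methyl-6-oxoheptanal, via ozonide 10 (not isolated)
Conditions: O3, CH2Cl2, −78 °C; then PPh3, −78 °C → rt
Reagents that add atoms: ozone, [O-][O+]=O
Why: Ozonolysis with reductive work-up cleaves the only C=C bond to a methyl ketone and an aldehyde, a 1,6-dicarbonyl pair set up for ring contraction, and silyl ethers are inert at −78 °C.

Step 7
Reactants: 11 (3S,4S)-3-{2-[(TBS)oxy]butyl}-4-{2-[(TBDPS)oxy]ethyl}-3-methyl-6-oxoheptanal
Product: 13 1-[(4R,5R)-4-{2-[(TBS)oxy]butyl}-5-{2-[(TBDPS)oxy]ethyl}-4-methylcyclopent-1-en-1-yl]ethan-1-one, via aldol adduct 12 (not isolated)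
Conditions: KOH, MeOH/THF/H2O, 0 °C → rt
Reagents that add atoms: none
Why: Intramolecular aldol condensation (5-enolexo-exo-trig) in which the ketone-flanked methylene attacks the aldehyde and dehydration gives the conjugated 1-acetylcyclopentene, whereas enolisation of the aldehyde would have to occur at a neopentyl CH2 and lead to a more hindered alkene; the two existing stereocentres carry no acidic hydrogen.

Step 8
Reactants: 13 1-[(4R,5R)-4-{2-[(TBS)oxy]butyl}-5-{2-[(TBDPS)oxy]ethyl}-4-methylcyclopent-1-en-1-yl]ethan-1-one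
Product: 14 1-[(1S,2S,3R)-3-{2-[(TBS)oxy]butyl}-2-{2-[(TBDPS)oxy]ethyl}-3-methylcyclopentyl]ethan-1-one
Conditions: H2 (1 atm), Pd/C (10 % Pd), EtOAc, rt
Reagents that add atoms: none
Why: Heterogeneous hydrogenation of the enone C=C from the face opposite the allylic silyloxyethyl arm and the C-3 methyl should deliver hydrogen to C-1 anti to that arm, setting the (1S) centre with the acetyl group cis to the arm (the kinetic, less stable arrangement, as in the hydrogenation of 16-dehydro-20-oxo steroids).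

Step 9
Reactants: 14 1-[(1S,2S,3R)-3-{2-[(TBS)oxy]butyl}-2-{2-[(TBDPS)oxy]ethyl}-3-methylcyclopentyl]ethan-1-one; 15 5-bromo-2-methylpent-2-ene
Product: 16 (2S)-2-[(1S,2S,3R)-3-{2-[(TBS)oxy]butyl}-2-{2-[(TBDPS)oxy]ethyl}-3-methylcyclopentyl]-6-methylhept-5-en-2-ol
Conditions: 15 (3 equiv), Mg, THF, rt; CeCl3 (anhydrous, 3 equiv), THF, −78 °C; then 14, −78 °C; aq. NH4Cl
Reagents that add atoms: none
Why: The alkylcerium dichloride formed from the Grignard reagent of 15 and CeCl3 adds in a polar 1,2-fashion to the acetyl carbonyl of 14, the oxophilic, weakly basic reagent activating C=O without enolising the ketone, which would scramble C-1. The closest known reaction type is the Grignard or organocerium addition to α-branched methyl ketones, as used to build 20-hydroxy steroid side chains from 17β-acetyl steroids, which show the same arrangement of an acetyl group on a five-membered ring next to a more substituted ring carbon. No ring is closed. The new carbinol centre is set by 1,2-induction from C-1 (Felkin–Anh): the ring bond to C-2, the methine that carries the cis silyloxyethyl arm, stands anti to the incoming nucleophile, the acetyl methyl lies next to the C-1 hydrogen, and attack past that hydrogen gives the (S)-alcohol. The step needs facial selectivity at the carbonyl and freedom from enolisation; the cis arm on C-2 and the cis methyl on C-3 close one face, and the cerium reagent at −78 °C secures the second. The silyl ethers and the trisubstituted alkene of the reagent are inert, and the addition both brings in all six side-chain carbons and turns the epimerisable C-1 centre into a fixed one.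

Step 10
Reactants: 16 (2S)-2-[(1S,2S,3R)-3-{2-[(TBS)oxy]butyl}-2-{2-[(TBDPS)oxy]ethyl}-3-methylcyclopentyl]-6-methylhept-5-en-2-ol
Product: 17 triethylsilyl ether of 16 (tertiary O–TES)
Conditions: TESOTf, 2,6-lutidine, CH2Cl2, −78 → 0 °C
Reagents that add atoms: triethylsilyl triflate, CC[Si](CC)(CC)OS(=O)(=O)C(F)(F)F
Why: Silylation of the hindered tertiary hydroxyl by the silyl triflate method prevents its 5-exo attack on the epoxide that steps 11 and 12 pass through.

Step 11
Reactants: 17 triethylsilyl ether of 16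
Product: 18 triethyl({(2S)-4-[(2S)-3,3-dimethyloxiran-2-yl]-2-[(1S,2S,3R)-3-{2-[(TBS)oxy]butyl}-2-{2-[(TBDPS)oxy]ethyl}-3-methylcyclopentyl]butan-2-yl}oxy)silane
Conditions: L-fructose-derived ketone 1,2:4,5-di-O-isopropylidene-β-L-erythro-2,3-hexodiulo-2,6-pyranose (30 mol %), Oxone (2KHSO5·KHSO4·K2SO4), K2CO3, Bu4NHSO4, MeCN/CH2(OMe)2/aq. Na2B4O7 buffer, 0 °C
Reagents that add atoms: potassium peroxymonosulfate (active part of Oxone), [K+].[O-]S(=O)(=O)OO
Why: Shi asymmetric epoxidation (chiral dioxirane, spiro transition state) of the only alkene, an electron-rich trisubstituted one; the new centre is remote from the others, so the L-configured ketone should set the (S)-epoxide by reagent control.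

Step 12
Reactants: 18 (S)-epoxide
Product: 19 (3S,6S)-6-[(1S,2S,3R)-3-{2-[(TBS)oxy]butyl}-2-{2-[(TBDPS)oxy]ethyl}-3-methylcyclopentyl]-2-methyl-6-[(triethylsilyl)oxy]hept-1-en-3-ol
Conditions: Et2AlCl, lithium 2,2,6,6-tetramethylpiperidide, PhMe, 0 °C; then aq. KNaC4H4O6
Reagents that add atoms: none
Why: Aluminium amide-promoted isomerisation of a trisubstituted epoxide to an allylic alcohol (syn β-elimination) in which a methyl proton is removed while the tertiary C–O bond breaks, so the secondary C–O bond and its (S) configuration are kept and the isopropenyl group appears.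

Step 13
Reactants: 19 (3S,6S)-allylic alcohol
Product: 20 (3S,6S)-6-[(1S,2S,3R)-3-{2-[(TBS)oxy]butyl}-2-{2-[(TBDPS)oxy]ethyl}-3-methylcyclopentyl]-2-methyl-6-[(triethylsilyl)oxy]hept-1-en-3-yl acetate
Conditions: Ac2O, pyridine, DMAP (cat.), CH2Cl2, rt
Reagents that add atoms: acetic anhydride, CC(=O)OC(C)=O
Why: DMAP-catalysed acylation of the only free hydroxyl installs the acetate of the target, which then protects this oxygen during the oxidation.

Step 14
Reactants: 20 silylated acetate
Product: 21 (3S,6S)-6-hydroxy-6-[(1S,2S,3R)-3-(2-hydroxybutyl)-2-(2-hydroxyethyl)-3-methylcyclopentyl]-2-methylhept-1-en-3-yl acetate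
Conditions: Bu4NF, AcOH, THF, rt → 40 °C
Reagents that add atoms: none
Why: Fluoride cleavage of all three silyl ethers, with acetic acid buffering so that the alkoxides formed neither remove nor shift the acetate.

Step 15
Reactants: 21 triol acetate
Product: 23 (3S)-5-[(1S,4aS,5R,7aS)-3-hydroxy-1,5-dimethyl-5-(2-oxobutyl)octahydrocyclopenta[c]pyran-1-yl]-2-methylpent-1-en-3-yl acetate (lactol; both anomers), via keto aldehyde 22 (not isolated)
Conditions: (COCl)2, DMSO, CH2Cl2, −78 °C; Et3N, −78 → 0 °C
Reagents that add atoms: none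
Why: Swern oxidation converts the primary alcohol to the aldehyde and the secondary alcohol to the ethyl ketone, leaves the tertiary alcohol and the allylic acetate untouched, and leaves no oxidant behind when the aldehyde is captured by the cis tertiary hydroxyl as a six-membered lactol, the form in which the material should be isolated.

Step 16
Reactants: 23 lactol
Product: 25 (3S,6S)-6-hydroxy-2-methyl-6-[(1S,3aR,8aS)-3a,6-dimethyl-5-oxo-1,2,3,3a,4,5,8,8a-octahydroazulen-1-yl]hept-1-en-3-yl acetate, via aldol adduct 24 (not isolated)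
Conditions: piperidine, AcOH (0.5 equiv each), 4 Å MS, PhMe, 70 °C
Reagents that add atoms: none
Why: Amine/acid-catalysed intramolecular aldol condensation (7-enolendo-exo-trig) of a lactol that is the ring-closed tautomer of a δ-hydroxy aldehyde and reacts by ring–chain equilibrium through that open form: the ethyl CH2 of the ketone adds to the formyl carbon and E1cB loss of water gives the α-methyl enone, while the two possible five-ring closures would give trans-fused bicyclo[3.3.0]octenes and are excluded by strain, and the weakly basic medium spares the acetate.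

## Compound list

1 | 3-[(tert-butyldiphenylsilyl)oxy]propanal | O=CCCO[Si](c1ccccc1)(c1ccccc1)C(C)(C)C | starting material
2 | 2-(triphenylphosphoranylidene)propanal | CC(C=O)=P(c1ccccc1)(c1ccccc1)c1ccccc1 | starting material
3 | (2E)-5-[(TBDPS)oxy]-2-methylpent-2-enal | O=C/C(C)=C/CCO[Si](c1ccccc1)(c1ccccc1)C(C)(C)C | intermediate
4 | isoprene (2-methylbuta-1,3-diene) | C=CC(C)=C | starting material
5 | (1S,6R)-6-{2-[(TBDPS)oxy]ethyl}-1,4-dimethylcyclohex-3-ene-1-carbaldehyde | CC1=CC[C@](C)(C=O)[C@@H](CCO[Si](c2ccccc2)(c2ccccc2)C(C)(C)C)C1 | intermediate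
6 | methyl enol ether of the homologated aldehyde: 5 with CHO replaced by CH=CH–OMe, E/Z mixture, (1S,6R) | CC1=CC[C@](C)(C=COC)[C@@H](CCO[Si](c2ccccc2)(c2ccccc2)C(C)(C)C)C1 | intermediate (not isolated)
7 | 2-[(1R,6R)-6-{2-[(TBDPS)oxy]ethyl}-1,4-dimethylcyclohex-3-en-1-yl]acetaldehyde | CC1=CC[C@](C)(CC=O)[C@@H](CCO[Si](c2ccccc2)(c2ccccc2)C(C)(C)C)C1 | intermediate
8 | 1-[(1R,6R)-6-{2-[(TBDPS)oxy]ethyl}-1,4-dimethylcyclohex-3-en-1-yl]butan-2-ol (both C-2 epimers) | CC1=CC[C@](C)(CC(O)CC)[C@@H](CCO[Si](c2ccccc2)(c2ccccc2)C(C)(C)C)C1 | intermediate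
9 | TBS ether of 8 | CC1=CC[C@](C)(CC(CC)O[Si](C)(C)C(C)(C)C)[C@@H](CCO[Si](c2ccccc2)(c2ccccc2)C(C)(C)C)C1 | intermediate
10 | ozonide (1,2,4-trioxolane) of 9 | CC12C[C@H](CCO[Si](c3ccccc3)(c3ccccc3)C(C)(C)C)[C@@](C)(CC(CC)O[Si](C)(C)C(C)(C)C)CC(OO1)O2 | intermediate (not isolated)
11 | (3S,4S)-3-{2-[(TBS)oxy]butyl}-4-{2-[(TBDPS)oxy]ethyl}-3-methyl-6-oxoheptanal | CC(=O)C[C@H](CCO[Si](c1ccccc1)(c1ccccc1)C(C)(C)C)[C@@](C)(CC(CC)O[Si](C)(C)C(C)(C)C)CC=O | intermediate
12 | aldol adduct: 2-acetyl-3-hydroxycyclopentane carrying the arms of 13 (new centres undefined) | CC(=O)C1C(O)C[C@](C)(CC(CC)O[Si](C)(C)C(C)(C)C)[C@H]1CCO[Si](c2ccccc2)(c2ccccc2)C(C)(C)C | intermediate (not isolated)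
13 | 1-[(4R,5R)-4-{2-[(TBS)oxy]butyl}-5-{2-[(TBDPS)oxy]ethyl}-4-methylcyclopent-1-en-1-yl]ethan-1-one | CC(=O)C1=CC[C@](C)(CC(CC)O[Si](C)(C)C(C)(C)C)[C@H]1CCO[Si](c2ccccc2)(c2ccccc2)C(C)(C)C | intermediate
14 | 1-[(1S,2S,3R)-3-{2-[(TBS)oxy]butyl}-2-{2-[(TBDPS)oxy]ethyl}-3-methylcyclopentyl]ethan-1-one | CC(=O)[C@H]1CC[C@](C)(CC(CC)O[Si](C)(C)C(C)(C)C)[C@H]1CCO[Si](c2ccccc2)(c2ccccc2)C(C)(C)C | intermediate
15 | 5-bromo-2-methylpent-2-ene | CC(C)=CCCBr | starting material
16 | (2S)-2-[(1S,2S,3R)-3-{2-[(TBS)oxy]butyl}-2-{2-[(TBDPS)oxy]ethyl}-3-methylcyclopentyl]-6-methylhept-5-en-2-ol | CC(C)=CCC[C@](C)(O)[C@H]1CC[C@](C)(CC(CC)O[Si](C)(C)C(C)(C)C)[C@H]1CCO[Si](c2ccccc2)(c2ccccc2)C(C)(C)C | intermediate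
17 | triethylsilyl ether of 16 | CC(C)=CCC[C@](C)(O[Si](CC)(CC)CC)[C@H]1CC[C@](C)(CC(CC)O[Si](C)(C)C(C)(C)C)[C@H]1CCO[Si](c2ccccc2)(c2ccccc2)C(C)(C)C | intermediate
18 | (S)-epoxide of 17: triethyl({(2S)-4-[(2S)-3,3-dimethyloxiran-2-yl]-2-[cyclopentyl unit of 16]butan-2-yl}oxy)silane | CC1(C)O[C@H]1CC[C@](C)(O[Si](CC)(CC)CC)[C@H]2CC[C@](C)(CC(CC)O[Si](C)(C)C(C)(C)C)[C@H]2CCO[Si](c3ccccc3)(c3ccccc3)C(C)(C)C | intermediate
19 | (3S,6S)-6-[cyclopentyl unit of 16]-2-methyl-6-[(triethylsilyl)oxy]hept-1-en-3-ol | C=C(C)[C@H](CC[C@](C)(O[Si](CC)(CC)CC)[C@H]1CC[C@](C)(CC(CC)O[Si](C)(C)C(C)(C)C)[C@H]1CCO[Si](c2ccccc2)(c2ccccc2)C(C)(C)C)O | intermediate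
20 | acetate of 19 | C=C(C)[C@H](CC[C@](C)(O[Si](CC)(CC)CC)[C@H]1CC[C@](C)(CC(CC)O[Si](C)(C)C(C)(C)C)[C@H]1CCO[Si](c2ccccc2)(c2ccccc2)C(C)(C)C)OC(C)=O | intermediate
21 | (3S,6S)-6-hydroxy-6-[(1S,2S,3R)-3-(2-hydroxybutyl)-2-(2-hydroxyethyl)-3-methylcyclopentyl]-2-methylhept-1-en-3-yl acetate | C=C(C)[C@H](CC[C@](C)(O)[C@H]1CC[C@](C)(CC(O)CC)[C@H]1CCO)OC(C)=O | intermediate
22 | (3S,6S)-6-hydroxy-2-methyl-6-[(1S,2S,3R)-3-methyl-3-(2-oxobutyl)-2-(2-oxoethyl)cyclopentyl]hept-1-en-3-yl acetate (open-chain keto aldehyde) | C=C(C)[C@H](CC[C@](C)(O)[C@H]1CC[C@](C)(CC(=O)CC)[C@H]1CC=O)OC(C)=O | intermediate (not isolated)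
23 | (3S)-5-[(1S,4aS,5R,7aS)-3-hydroxy-1,5-dimethyl-5-(2-oxobutyl)octahydrocyclopenta[c]pyran-1-yl]-2-methylpent-1-en-3-yl acetate (lactol form of 22, both anomers) | C=C(C)[C@H](CC[C@]1(C)OC(O)C[C@H]2[C@@H]1CC[C@]2(C)CC(=O)CC)OC(C)=O | intermediate
24 | (3S,6S)-6-hydroxy-6-[(1S,3aR,8aS)-7-hydroxy-3a,6-dimethyl-5-oxodecahydroazulen-1-yl]-2-methylhept-1-en-3-yl acetate (aldol adduct, new centres undefined) | C=C(C)[C@H](CC[C@](C)(O)[C@H]1CC[C@]2(C)CC(=O)C(C)C(O)C[C@@H]12)OC(C)=O | intermediate (not isolated)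
25 | (3S,6S)-6-hydroxy-2-methyl-6-[(1S,3aR,8aS)-3a,6-dimethyl-5-oxo-1,2,3,3a,4,5,8,8a-octahydroazulen-1-yl]hept-1-en-3-yl acetate | C=C(C)[C@H](CC[C@](C)(O)[C@H]1CC[C@]2(C)CC(=O)C(C)=CC[C@@H]12)OC(C)=O | target

## Step count and risks

Total step count: 16. Longest linear sequence: 16 steps (from 1).

Steps most likely to fail:

Step 2. The β-alkyl-α-methyl enal may bind the cationic catalyst poorly, so that turnover is slow or the two faces of the enal are not well distinguished. Fallback, setting out from 3 and 4 and returning at 5: a Diels–Alder reaction promoted by the achiral Lewis acid MeAlCl2 (CH2Cl2, −78 → −20 °C) should give the racemic trans aldehyde F1. Condensation with (1R,2R)-N,N′-dimethyl-1,2-diphenylethane-1,2-diamine (4 Å MS, Et2O) should convert it into two diastereomeric imidazolidines; no new stereocentre arises because the diamine is C2-symmetric. These are separated by chromatography into the wanted aminal F2 and the aminal of the enantiomeric aldehyde F3, which is set aside. Mild acid hydrolysis of F2 (aq. HCl/Et2O) releases 5 and the diamine.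

Step 9. Enolisation of the methyl ketone by the organometallic reagent (loss of material and epimerisation at C-1) or weak facial discrimination at the carbonyl may lower the yield of the (S)-carbinol. Fallback, setting out from 14 and returning at 21: non-basic radical union by ketyl–olefin coupling with SmI2, methyl acrylate and t-BuOH in THF at 0 °C should give, after lactonisation, the γ-lactone F4, in which the carbinol oxygen is held in a temporary ring and the diastereomers can be separated. Addition of isopropenyllithium (from 2-bromopropene and t-BuLi, THF, −78 °C) should open the lactone to the hydroxy enone F5. CBS reduction with the (R)-2-methyl-CBS-oxazaborolidine and catecholborane should give the (3S)-diol F6, and Ac2O/pyridine should acetylate only the secondary hydroxyl to give the monoacetate F7. Bu4NF/AcOH then removes the two silyl groups to give 21; this path also bypasses steps 10 to 12.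

Step 16. Ring closure to the seven-membered enone may be slow under the mild amine/acid catalysis because most of the material rests in the lactol form, with intermolecular condensation or partial loss of the acetate taking over. Fallback, setting out from 23 and returning at 25: the order of the end-game is changed so that the ring is closed by hydroxide enolate chemistry on deacetylated material and the acetate is put on last. KOH in MeOH/H2O (rt → 50 °C) should effect the aldol condensation with concurrent acetate cleavage to give the diol enone F8. Ac2O, pyridine and DMAP (cat.) at 0 °C should then acetylate the secondary allylic hydroxyl selectively, the tertiary carbinol being inert, to give 25.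

## Further compounds

F1 | step 2 | racemic trans-6-{2-[(TBDPS)oxy]ethyl}-1,4-dimethylcyclohex-3-ene-1-carbaldehyde (5 and its enantiomer) | CC1=CC[C@](C)(C=O)[C@@H](CCO[Si](c2ccccc2)(c2ccccc2)C(C)(C)C)C1.CC1=CC[C@@](C)(C=O)[C@H](CCO[Si](c2ccccc2)(c2ccccc2)C(C)(C)C)C1
F2 | step 2 | (4R,5R)-1,3-dimethyl-4,5-diphenylimidazolidine aminal of 5 | CN1C([C@@]2(C)CC=C(C)C[C@@H]2CCO[Si](c3ccccc3)(c3ccccc3)C(C)(C)C)N(C)[C@H](c2ccccc2)[C@H]1c1ccccc1
F3 | step 2 | (4R,5R)-1,3-dimethyl-4,5-diphenylimidazolidine aminal of the enantiomer of 5 (set aside) | CN1C([C@]2(C)CC=C(C)C[C@H]2CCO[Si](c3ccccc3)(c3ccccc3)C(C)(C)C)N(C)[C@H](c2ccccc2)[C@H]1c1ccccc1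
F4 | step 9 | (5S)-5-[(1S,2S,3R)-3-{2-[(TBS)oxy]butyl}-2-{2-[(TBDPS)oxy]ethyl}-3-methylcyclopentyl]-5-methyloxolan-2-one | O=C1CC[C@](C)(O1)[C@H]2CC[C@](C)(CC(CC)O[Si](C)(C)C(C)(C)C)[C@H]2CCO[Si](c3ccccc3)(c3ccccc3)C(C)(C)C
F5 | step 9 | (6S)-6-hydroxy-2-methyl-6-[cyclopentyl unit of 16]hept-1-en-3-one | C=C(C)C(=O)CC[C@](C)(O)[C@H]1CC[C@](C)(CC(CC)O[Si](C)(C)C(C)(C)C)[C@H]1CCO[Si](c2ccccc2)(c2ccccc2)C(C)(C)C
F6 | step 9 | (3S,6S)-2-methyl-6-[cyclopentyl unit of 16]hept-1-ene-3,6-diol | C=C(C)[C@H](CC[C@](C)(O)[C@H]1CC[C@](C)(CC(CC)O[Si](C)(C)C(C)(C)C)[C@H]1CCO[Si](c2ccccc2)(c2ccccc2)C(C)(C)C)O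
F7 | step 9 | (3S,6S)-6-hydroxy-2-methyl-6-[cyclopentyl unit of 16]hept-1-en-3-yl acetate | C=C(C)[C@H](CC[C@](C)(O)[C@H]1CC[C@](C)(CC(CC)O[Si](C)(C)C(C)(C)C)[C@H]1CCO[Si](c2ccccc2)(c2ccccc2)C(C)(C)C)OC(C)=O
F8 | step 16 | (1S,3aR,8aS)-1-[(2S,5S)-2,5-dihydroxy-6-methylhept-6-en-2-yl]-3a,6-dimethyl-2,3,3a,4,8,8a-hexahydroazulen-5(1H)-one | C=C(C)[C@H](CC[C@](C)(O)[C@H]1CC[C@]2(C)CC(=O)C(C)=CC[C@@H]12)O
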